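**Retrosynthetic overview**
- The target is a (+)-pinoresinol unit joined through its C5 to C5′ of (2R,3R)-taxifolin. The flavanonol rings and their two stereocentres are bought, so only the furofuran is built.
- Last C–C bond: Suzuki coupling of a 5-iodofurofuran with a taxifolin 5′-boronate, then global deprotection.
- Key disconnection: the two benzylic C–O bonds (C7–O and C7′–O) of the furofuran, closed together by a twofold dehydrogenative cycloetherification of (8R,8′R)-secoisolariciresinol. This sets C7 and C7′.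
- C8–C8′ (both R) comes from an auxiliary-controlled oxidative enolate homocoupling of a dihydroferulic imide.
- Ring order: first tetrahydrofuran ring, then the second (furofuran), then the biaryl bond to the ready-made chromanone.

Assumption: dihydroferulic acid, the valine-derived oxazolidinone and natural (+)-taxifolin are taken as cheap catalogue materials; the orthoformate carbon introduced on the catechol is an unassigned epimer mixture that is removed in the last step.

**Step 1**
Reactants: 1 dihydroferulic acid [3-(4-hydroxy-3-methoxyphenyl)propanoic acid]; 2 (S)-4-isopropyl-1,3-oxazolidin-2-one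
Product: 4 (4S)-4-isopropyl-3-{3-[3-methoxy-4-(pivaloyloxy)phenyl]propanoyl}-1,3-oxazolidin-2-one, via mixed pivalic anhydride 3 (not isolated)
Conditions: PivCl (2.3 equiv), Et3N (3.5 equiv), DMAP (5 mol %), THF, −20 → 0 °C; then LiCl (1.1 equiv), 2 (1.05 equiv), 0 °C → rt
Reagents that add atoms: pivaloyl chloride, CC(C)(C)C(=O)Cl
Why: One-pot mixed-anhydride N-acylation in which excess pivaloyl chloride esterifies the phenol and activates the acid, and the LiCl-activated oxazolidinone attacks the unhindered carbonyl of the anhydride; no stereocentre is formed.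

**Step 2**
Reactants: 4 the imide (2 equiv)
Product: 5 (2R,3R)-2,3-bis[3-methoxy-4-(pivaloyloxy)benzyl]-1,4-bis[(4S)-4-isopropyl-2-oxo-1,3-oxazolidin-3-yl]butane-1,4-dione
Conditions: LiN(iPr)2 (1.1 equiv), THF, −78 °C; TiCl4 (1.1 equiv), −78 °C → rt; crystallization
Reagents that add atoms: none
Why: Oxidative enolate homocoupling (single-electron oxidation of the titanium enolate) in which each (Z)-enolate is shielded by the isopropyl group, so the two α-carbons join through their open faces and give the (R,R) C8–C8′ dimer, while the hindered aryl pivalates are inert to the amide base at −78 °C.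

**Step 3**
Reactants: 5 the (R,R) bis-imide
Product: 6 (−)-secoisolariciresinol [(2R,3R)-2,3-bis(4-hydroxy-3-methoxybenzyl)butane-1,4-diol]
Conditions: LiAlH4 (8 equiv), THF, 0 °C → rt; then aq. HCl (1 M) to pH 4
Reagents that add atoms: none
Why: Hydride reduction cleaves both N-acyl oxazolidinones to primary alcohols and both aryl pivalates to phenols, and C8 and C8′ are not touched.

**Step 4**
Reactants: 6 (−)-secoisolariciresinol
Product: 8 (+)-pinoresinol [(1S,3aR,4S,6aR)-1,4-bis(4-hydroxy-3-methoxyphenyl)tetrahydro-1H,3H-furo[3,4-c]furan], via (+)-lariciresinol 7 (not isolated)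
Conditions: DDQ (2.05 equiv, four portions), 2,6-di-tert-butylpyridine (20 mol %), CH2Cl2/THF (4:1), −20 → 0 °C
Reagents that add atoms: none
Why: Proposed new method: twofold dehydrogenative cycloetherification of a free-phenolic 2,3-dibenzylbutane-1,4-diol, in which DDQ takes hydride from the benzylic CH2 para to each phenol (charge-transfer complex, then loss of the phenolic proton) to give a p-quinone methide that the γ′-hydroxyl captures by 5-exo oxa-conjugate addition, first to 7 and then, through the same quinone methide that closes pinoresinol in lignan biosynthesis, to the cis-fused bicycle, so that C7 and C7′ (both S) are set under substrate control with each aryl group exo and trans to the neighbouring C8/C8′ substituent, the concave-face C7–H of the product being shielded from over-oxidation; the closest known reaction type is the DDQ oxidation of 4-alkylphenols to quinone methides with intermolecular capture by methanol (benzylic C–H etherification).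

**Step 5**
Reactants: 8 (+)-pinoresinol
Product: 9 (+)-5-iodopinoresinol [4-[(1S,3aR,4S,6aR)-4-(4-hydroxy-3-methoxyphenyl)tetrahydro-1H,3H-furo[3,4-c]furan-1-yl]-2-iodo-6-methoxyphenol]
Conditions: NaI (0.6 equiv), NaOCl (0.6 equiv), NaOH (2.2 equiv), MeOH/H2O, 0 °C; then aq. NaH2PO4; unreacted 8 recovered and recycled
Reagents that add atoms: sodium iodide, [Na+].[I-]
Why: Electrophilic aromatic iodination of the phenolate goes ortho to the oxygen (para is blocked), the two rings are equivalent by the C2 axis so any mono-iodide is 9, and a substoichiometric iodine source keeps di-iodination low.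

**Step 6**
Reactants: 10 (+)-taxifolin [(2R,3R)-2-(3,4-dihydroxyphenyl)-3,5,7-trihydroxychroman-4-one]
Product: 12 (2R,3R)-3,7-bis(tert-butyldimethylsilyloxy)-2-(2-ethoxy-1,3-benzodioxol-5-yl)-5-hydroxychroman-4-one, via cyclic orthoformate 11 (not isolated)
Conditions: HC(OEt)3 (3 equiv), PPTS (5 mol %), THF, 60 °C, EtOH distilled off; evaporate; then TBSCl (2.5 equiv), imidazole (5 equiv), DMF, rt → 40 °C
Reagents that add atoms: triethyl orthoformate, CCOC(OCC)OCC; tert-butyldimethylsilyl chloride, CC(C)(C)[Si](C)(C)Cl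
Why: Acid-catalysed transorthoesterification ties only the catechol into a five-membered cyclic orthoformate (a benzodioxole), then silylation takes the acidic 7-phenol and the 3-alcohol while the chelated 5-OH stays free; C2 and C3 are untouched.

**Step 7**
Reactants: 12 the protected taxifolin
Product: 13 (2R,3R)-3,7-bis(tert-butyldimethylsilyloxy)-2-[2-ethoxy-7-(4,4,5,5-tetramethyl-1,3,2-dioxaborolan-2-yl)-1,3-benzodioxol-5-yl]-5-hydroxychroman-4-one
Conditions: [Ir(OMe)(cod)]2 (2.5 mol %), 4,4′-di-tert-butyl-2,2′-bipyridine (5 mol %), B2pin2 (1.5 equiv), THF, 60 °C; MeOH quench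
Reagents that add atoms: bis(pinacolato)diboron, CC1(C)OB(OC1(C)C)B1OC(C)(C)C(C)(C)O1
Why: Iridium-catalysed aromatic C–H borylation goes to the C–H ortho to a benzodioxole oxygen that has a free neighbour (C5′), because C2′ and C6′ lie next to the bulky C2 substituent and C6 and C8 are flanked on both sides.

**Step 8**
Reactants: 9 (+)-5-iodopinoresinol; 13 the taxifolin 5′-boronate (1.2 equiv)
Product: 14 4-[(1S,3aR,4S,6aR)-4-(4-hydroxy-3-methoxyphenyl)tetrahydro-1H,3H-furo[3,4-c]furan-1-yl]-2-{6-[(2R,3R)-3,7-bis(tert-butyldimethylsilyloxy)-5-hydroxy-4-oxochroman-2-yl]-2-ethoxy-1,3-benzodioxol-4-yl}-6-methoxyphenol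
Conditions: Pd(OAc)2 (5 mol %), SPhos (10 mol %), K3PO4 (3 equiv), THF/H2O (10:1), degassed, 40 °C
Reagents that add atoms: none
Why: Suzuki–Miyaura coupling in which SPhos-ligated zerovalent palladium inserts into the C–I bond next to the free phenol and couples with the ortho-oxygenated boronate, giving a biaryl with only two ortho substituents and therefore no fixed axis; no stereocentre is involved.

**Step 9**
Reactants: 14 the protected biaryl
Product: 15 the target, (2R,3R)-2-{3,4-dihydroxy-5-[2-hydroxy-5-[(1S,3aR,4S,6aR)-4-(4-hydroxy-3-methoxyphenyl)tetrahydro-1H,3H-furo[3,4-c]furan-1-yl]-3-methoxyphenyl]phenyl}-3,5,7-trihydroxychroman-4-one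
Conditions: HF·pyridine (20 equiv), pyridine, THF/MeOH (1:1), 0 °C → rt; aq. NaH2PO4 work-up
Reagents that add atoms: none
Why: Fluoride cleaves both silyl ethers and the mildly acidic methanol exchanges the cyclic orthoformate out as trimethyl orthoformate (desilylation plus acetal exchange), under conditions too mild to ionize the p-hydroxybenzyl ethers of the furofuran or to open or epimerize the flavanonol.

**Compound list**
1 | dihydroferulic acid | COc1cc(CCC(=O)O)ccc1O | starting material
2 | (S)-4-isopropyl-1,3-oxazolidin-2-one | CC(C)[C@H]1COC(=O)N1 | starting material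
3 | 3-[3-methoxy-4-(pivaloyloxy)phenyl]propanoic pivalic anhydride (not isolated) | COc1cc(CCC(=O)OC(=O)C(C)(C)C)ccc1OC(=O)C(C)(C)C | intermediate
4 | (4S)-4-isopropyl-3-{3-[3-methoxy-4-(pivaloyloxy)phenyl]propanoyl}-1,3-oxazolidin-2-one | COc1cc(CCC(=O)N2[C@@H](C(C)C)COC2=O)ccc1OC(=O)C(C)(C)C | intermediate
5 | (2R,3R)-2,3-bis[3-methoxy-4-(pivaloyloxy)benzyl]succinic bis-imide of 2 | COc1cc(C[C@@H](C(=O)N2[C@@H](C(C)C)COC2=O)[C@@H](Cc2ccc(OC(=O)C(C)(C)C)c(OC)c2)C(=O)N2[C@@H](C(C)C)COC2=O)ccc1OC(=O)C(C)(C)C | intermediate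
6 | (−)-secoisolariciresinol (8R,8′R) | COc1cc(C[C@@H](CO)[C@H](CO)Cc2ccc(O)c(OC)c2)ccc1O | intermediate
7 | (+)-lariciresinol (7S,8R,8′R; not isolated) | COc1cc([C@H]2OC[C@H](Cc3ccc(O)c(OC)c3)[C@@H]2CO)ccc1O | intermediate
8 | (+)-pinoresinol (7S,7′S,8R,8′R) | COc1cc([C@H]2OC[C@H]3[C@@H]2CO[C@@H]3c2ccc(O)c(OC)c2)ccc1O | intermediate
9 | (+)-5-iodopinoresinol | COc1cc([C@H]2OC[C@H]3[C@@H]2CO[C@@H]3c2cc(OC)c(O)c(I)c2)ccc1O | intermediate
10 | (+)-taxifolin (2R,3R) | Oc1ccc(cc1O)[C@H]1Oc2cc(O)cc(O)c2C(=O)[C@@H]1O | starting material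
11 | taxifolin 3′,4′-O-(ethoxymethylene) orthoformate (not isolated; orthoformate carbon unassigned) | CCOC1Oc2ccc(cc2O1)[C@H]1Oc2cc(O)cc(O)c2C(=O)[C@@H]1O | intermediate
12 | 3,7-bis-O-TBS-3′,4′-O-(ethoxymethylene)taxifolin | CCOC1Oc2ccc(cc2O1)[C@H]1Oc2cc(O[Si](C)(C)C(C)(C)C)cc(O)c2C(=O)[C@@H]1O[Si](C)(C)C(C)(C)C | intermediate
13 | 5′-(pinacolboryl) derivative of 12 | CCOC1Oc2c(B3OC(C)(C)C(C)(C)O3)cc(cc2O1)[C@H]1Oc2cc(O[Si](C)(C)C(C)(C)C)cc(O)c2C(=O)[C@@H]1O[Si](C)(C)C(C)(C)C | intermediate
14 | protected 5-(taxifolin-5′-yl)pinoresinol | COc1cc([C@H]2OC[C@H]3[C@@H]2CO[C@@H]3c2cc(OC)c(O)c(-c3cc([C@H]4Oc5cc(O[Si](C)(C)C(C)(C)C)cc(O)c5C(=O)[C@@H]4O[Si](C)(C)C(C)(C)C)cc6OC(OCC)Oc36)c2)ccc1O | intermediate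
15 | target, 5-[(2R,3R)-taxifolin-5′-yl]-(+)-pinoresinol | COc1cc([C@H]2OC[C@H]3[C@@H]2CO[C@@H]3c2cc(OC)c(O)c(-c3cc([C@H]4Oc5cc(O)cc(O)c5C(=O)[C@@H]4O)cc(O)c3O)c2)ccc1O | target

**Totals**
Total step count: 9. Longest linear sequence: 7 steps (steps 1–5, 8, 9); the taxifolin branch is steps 6 and 7.

**Three steps most likely to fail**

Step 4 (the proposed new step). The risks are over-oxidation of the p-hydroxybenzyl ether C–H in 7 or 8, Friedel–Crafts closure to a cyclolignan, and phenol coupling. The fallback sets out from 6 and returns at 8, replacing direct dehydrogenation by known benzylic oxidation and cyclodehydration. 6 is peracetylated (Ac2O, pyridine) to secoisolariciresinol tetraacetate F1. Aerobic benzylic oxidation (N-hydroxyphthalimide, Co(OAc)2, O2, MeCN, 70 °C) gives the 7,7′-diketone tetraacetate F2. NaBH4/CeCl3 (MeOH, −20 °C) gives the 7,7′-diol tetraacetate F3, whose carbinol configuration does not matter. K2CO3/MeOH gives 7,7′-dihydroxysecoisolariciresinol F4. Catalytic camphorsulfonic acid in THF then closes both rings by the classical SN1 cyclodehydration of the p-hydroxybenzylic alcohols to 8.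

Step 7. The regiochemistry of the borylation on this polyfunctional substrate is untested, and the free 5-OH and the ketone may slow the catalyst. The fallback sets out from 9 and returns at 14; it reverses the polarity of the coupling and takes the C5′ handle from a flavanonol that already carries oxygen there. 9 is converted by Miyaura borylation (B2pin2, PdCl2(dppf), KOAc, dioxane, 80 °C) into pinoresinol-5-boronic acid pinacol ester F5. Commercial (+)-dihydromyricetin, the (2R,3R) 5′-hydroxy congener of taxifolin, gives with HC(OEt)3/PPTS the dihydromyricetin 3′,4′-orthoformate F6. TBSCl (1.05 equiv)/imidazole at 0 °C silylates the most acidic 7-OH to give the 7-O-TBS ether F7. PhNTf2/K2CO3 in acetone converts the 5′-phenol into the 5′-triflate F8. TBSCl/imidazole at 40 °C gives the 3,7-bis-O-TBS 5′-triflate F9. Suzuki coupling of F5 with F9 (Pd(OAc)2, SPhos, K3PO4, THF/H2O, 50 °C) gives 14.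

Step 2. The aryl pivalates may not survive the enolate and TiCl4 cleanly, and the diastereoselectivity of the dimerization may be modest. The fallback sets out from 4 and returns at 6; it builds C8–C8′ by two enolate C–C bond formations instead of oxidative dimerization. The sodium enolate of 4 (NaN(SiMe3)2, THF, −78 °C) is alkylated with tert-butyl bromoacetate (Evans alkylation) to give the (R)-succinate imide F10. LiBH4 (THF/H2O, 0 °C) followed by CF3CO2H gives the (R)-β-benzyl-γ-butyrolactone F11. Its lithium enolate (LiN(SiMe3)2, THF, −78 °C) adds to commercial 4-benzyloxy-3-methoxybenzaldehyde anti to the β-substituent to give the trans aldol lactone F12. H2, Pd/C in AcOH with a trace of HClO4 removes the benzylic hydroxyl and the O-benzyl group to give matairesinol 4-O-pivalate F13. LiAlH4 in THF then gives 6.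

**Further compounds**
F1 | step 4 | (−)-secoisolariciresinol tetraacetate | COc1cc(C[C@@H](COC(C)=O)[C@H](COC(C)=O)Cc2ccc(OC(C)=O)c(OC)c2)ccc1OC(C)=O
F2 | step 4 | 7,7′-dioxosecoisolariciresinol tetraacetate | COc1cc(C(=O)[C@@H](COC(C)=O)[C@H](COC(C)=O)C(=O)c2ccc(OC(C)=O)c(OC)c2)ccc1OC(C)=O
F3 | step 4 | 7,7′-dihydroxysecoisolariciresinol 4,4′,9,9′-tetraacetate (C7 and C7′ unassigned) | COc1cc(C(O)[C@@H](COC(C)=O)[C@H](COC(C)=O)C(O)c2ccc(OC(C)=O)c(OC)c2)ccc1OC(C)=O
F4 | step 4 | 7,7′-dihydroxysecoisolariciresinol (C7 and C7′ unassigned) | COc1cc(C(O)[C@@H](CO)[C@H](CO)C(O)c2ccc(O)c(OC)c2)ccc1O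
F5 | step 7 | (+)-pinoresinol-5-boronic acid pinacol ester | COc1cc([C@H]2OC[C@H]3[C@@H]2CO[C@@H]3c2cc(OC)c(O)c(B4OC(C)(C)C(C)(C)O4)c2)ccc1O
F6 | step 7 | (2R,3R)-dihydromyricetin 3′,4′-O-(ethoxymethylene) orthoformate | CCOC1Oc2c(O)cc(cc2O1)[C@H]1Oc2cc(O)cc(O)c2C(=O)[C@@H]1O
F7 | step 7 | 7-O-TBS ether of F6 | CCOC1Oc2c(O)cc(cc2O1)[C@H]1Oc2cc(O[Si](C)(C)C(C)(C)C)cc(O)c2C(=O)[C@@H]1O
F8 | step 7 | 5′-O-triflate of F7 | CCOC1Oc2c(OS(=O)(=O)C(F)(F)F)cc(cc2O1)[C@H]1Oc2cc(O[Si](C)(C)C(C)(C)C)cc(O)c2C(=O)[C@@H]1O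
F9 | step 7 | 3,7-bis-O-TBS 5′-O-triflate | CCOC1Oc2c(OS(=O)(=O)C(F)(F)F)cc(cc2O1)[C@H]1Oc2cc(O[Si](C)(C)C(C)(C)C)cc(O)c2C(=O)[C@@H]1O[Si](C)(C)C(C)(C)C
F10 | step 2 | tert-butyl (3R)-3-[3-methoxy-4-(pivaloyloxy)benzyl]-4-oxo-4-[(4S)-4-isopropyl-2-oxo-1,3-oxazolidin-3-yl]butanoate | COc1cc(C[C@H](CC(=O)OC(C)(C)C)C(=O)N2[C@@H](C(C)C)COC2=O)ccc1OC(=O)C(C)(C)C
F11 | step 2 | (4R)-4-[3-methoxy-4-(pivaloyloxy)benzyl]dihydrofuran-2(3H)-one | COc1cc(C[C@H]2COC(=O)C2)ccc1OC(=O)C(C)(C)C
F12 | step 2 | trans-3-[(4-benzyloxy-3-methoxyphenyl)(hydroxy)methyl]-4-[3-methoxy-4-(pivaloyloxy)benzyl]dihydrofuran-2(3H)-one (carbinol unassigned) | COc1cc(C[C@H]2COC(=O)[C@@H]2C(O)c2ccc(OCc3ccccc3)c(OC)c2)ccc1OC(=O)C(C)(C)C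
F13 | step 2 | (−)-matairesinol 4-O-pivalate (8R,8′R) | COc1cc(C[C@H]2COC(=O)[C@@H]2Cc2ccc(O)c(OC)c2)ccc1OC(=O)C(C)(C)C
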